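**Retrosynthetic overview**

1. The O6 ester is made last. Ring A (carbocycle C1–C10) is closed at C6–C7 by a chromium-mediated intramolecular Barbier allylation of a (bromomethyl)butenolide onto a Z-enal, which also creates the α-methylene lactone and relays C8 to C7 and C6 in one event.
2. The butenolide (ring C) comes from a C8 allylic alcohol by acylation and ring-closing metathesis; C8 is set by reagent-controlled vinylation of a C8 aldehyde.
3. C10 is set by decarboxylative asymmetric allylation of a racemic furanone allyl ester: the ester that activated C10 leaves as CO2 and its allyl group becomes C9 and C8.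
4. Ring B (O, C10, C1, C2, C3) is a cyclic vinylogous ester: C1–C2–C3 has the oxidation pattern of an ynoate (acyl carbon C1, β-carbon C3) and C10 carries the ring oxygen. An enynoate therefore serves as 1,3-bis-electrophile and allyl lactate, whose C10 bears OH and a temporary ester, as O-then-C nucleophile.
5. Order of ring formation: B (step 3), C (step 8), A (step 11).

Key step: step 3

Remark: atoms are numbered as in germacranes (C1 ring ketone carbon, C2 ring CH, C3 enol-ether carbon, C10 quaternary carbon, C12 lactone carbonyl, C13 exocyclic methylene); allyl lactate is used as the racemate because its stereocenter becomes a planar enolate in steps 3 and 4.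

**Route**

Step 1
Reactants: 1 (Z)-3-methylpent-2-en-4-yn-1-ol
Product: 2 tert-butyldimethyl{[(Z)-3-methylpent-2-en-4-yn-1-yl]oxy}silane
Conditions: TBSCl, imidazole, DMF, 0 °C to rt
Reagents that add atoms: tert-butyldimethylsilyl chloride (TBSCl), CC(C)(C)[Si](C)(C)Cl
Why: Silylation of the primary allylic alcohol masks O6 for the basic and organometallic steps, and the Z alkene C4=C5 of the purchased enynol is carried unchanged into the target.

Step 2
Reactants: 2 tert-butyldimethyl{[(Z)-3-methylpent-2-en-4-yn-1-yl]oxy}silane; 3 allyl chloroformate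
Product: 4 allyl (Z)-6-[(tert-butyldimethylsilyl)oxy]-4-methylhex-4-en-2-ynoate
Conditions: n-BuLi, THF, −78 °C; then 3, −78 to 0 °C
Reagents that add atoms: none
Why: Acylation of the lithium acetylide with a chloroformate (alkoxycarbonylation of a terminal alkyne) installs C1 at the acid oxidation level and makes C3 the β-carbon of an ynoate; the allyl ester is chosen so that later ester exchange with allyl lactate is degenerate.

Step 3
Reactants: 4 allyl (Z)-6-[(tert-butyldimethylsilyl)oxy]-4-methylhex-4-en-2-ynoate; 5 allyl lactate (racemic)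
Product: 7 allyl 5-{(Z)-4-[(tert-butyldimethylsilyl)oxy]but-2-en-2-yl}-2-methyl-3-oxo-2,3-dihydrofuran-2-carboxylate (racemic), via oxa-Michael adduct 6 (not isolated)
Conditions: NaH (1.1 equiv), THF, 0 °C, slow addition of 4, then rt; AcOH quench
Reagents that add atoms: none
Why: The sodium alkoxide of 5 adds to C3 of ynoate 4 (oxa-Michael, O–C3) to give enoate 6, whose lactate C–H at C10 is flanked by an ester and an ether oxygen; its enolate attacks the C1 ester carbonyl and expels allyloxide (Dieckmann condensation, C1–C10), so ring B is closed in one pot. The closest known reaction type is the Fiesselmann synthesis of 3-hydroxythiophene-2-carboxylates from thioglycolates and alkynoates and its oxygen variant, which gives 3-oxo-2,3-dihydrofuran-2-carboxylates from α-hydroxy esters. Ring B closes by a 5-exo-trig acyl substitution that needs the ester cis to the ether oxygen on C2=C3; the E and Z forms of 6 should interconvert by reversible alkoxide addition, so the cis form is drained. C10 is formed as a racemate on purpose, because step 4 passes through a planar enolate at this carbon and sets it by catalyst control. The step needs O-attack at C3 and not at C5 or at an ester carbonyl: C3 is the most electrophilic carbon of the linear ynoate, both esters carry the same allyl group so ester exchange changes nothing, and the vinylogous ester product has no acidic C–H next to C1 and is the thermodynamic sink.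

Step 4
Reactants: 7 allyl 5-{(Z)-4-[(tert-butyldimethylsilyl)oxy]but-2-en-2-yl}-2-methyl-3-oxo-2,3-dihydrofuran-2-carboxylate (racemic)
Product: 8 (R)-2-allyl-5-{(Z)-4-[(tert-butyldimethylsilyl)oxy]but-2-en-2-yl}-2-methylfuran-3(2H)-one
Conditions: Pd2(dba)3 (2.5 mol %), (R)-t-Bu-PHOX (6 mol %), toluene, 30 °C
Reagents that add atoms: none
Why: Oxidative addition of zerovalent palladium to the allyl ester, loss of CO2 and C-allylation of the resulting aromatic 3-oxidofuran enolate at C10 inside the chiral ligand pocket is a decarboxylative asymmetric allylic alkylation (Tsuji type), a stereoconvergent reaction known for α-oxygenated cyclic β-keto allyl esters; it should turn racemic C10 into the R center (ligand antipode to be chosen accordingly) while the activating ester is removed and its allyl group becomes C9 and C8.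

Step 5
Reactants: 8 (R)-2-allyl-5-{(Z)-4-[(tert-butyldimethylsilyl)oxy]but-2-en-2-yl}-2-methylfuran-3(2H)-one
Product: 10 2-{(2R)-5-{(Z)-4-[(tert-butyldimethylsilyl)oxy]but-2-en-2-yl}-2-methyl-3-oxo-2,3-dihydrofuran-2-yl}acetaldehyde, via vicinal diol 9 (not isolated)
Conditions: K2OsO4·2H2O (2 mol %), NMO, acetone/H2O, 0 °C; then NaIO4, rt
Reagents that add atoms: N-methylmorpholine N-oxide (NMO), C[N+]1([O-])CCOCC1
Why: Catalytic dihydroxylation should take the isolated monosubstituted alkene much faster than the trisubstituted C4=C5 and the C2=C3 bonds, both deactivated by conjugation with the C1 ketone, and periodate cleavage of the diol (Lemieux–Johnson type sequence) gives the C8 aldehyde under near-neutral conditions that avoid β-elimination of the ring oxygen.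

Step 6
Reactants: 10 2-{(2R)-5-{(Z)-4-[(tert-butyldimethylsilyl)oxy]but-2-en-2-yl}-2-methyl-3-oxo-2,3-dihydrofuran-2-yl}acetaldehyde; 11 vinyl bromide
Product: 12 (2R)-5-{(Z)-4-[(tert-butyldimethylsilyl)oxy]but-2-en-2-yl}-2-[(2S)-2-hydroxybut-3-en-1-yl]-2-methylfuran-3(2H)-one
Conditions: CrCl2 (3 equiv), N-[2-(4-isopropyl-4,5-dihydrooxazol-2-yl)-6-methylphenyl]methanesulfonamide (3.3 equiv, using the enantiomer that gives 12), Et3N (3.3 equiv), THF, rt; then NiCl2 (cat.), 10, 11, rt
Reagents that add atoms: none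
Why: Asymmetric Nozaki–Hiyama–Kishi reaction: the vinylchromium species formed with nickel catalysis adds only to the aldehyde (the vinylogous ester ketone is inert) without base that could trigger β-elimination, and the chiral sulfonamide ligand on chromium should set C8 as S by reagent control.

Step 7
Reactants: 12 (2R)-5-{(Z)-4-[(tert-butyldimethylsilyl)oxy]but-2-en-2-yl}-2-[(2S)-2-hydroxybut-3-en-1-yl]-2-methylfuran-3(2H)-one; 13 2-(bromomethyl)acrylic acid
Product: 14 (2S)-1-{(2R)-5-{(Z)-4-[(tert-butyldimethylsilyl)oxy]but-2-en-2-yl}-2-methyl-3-oxo-2,3-dihydrofuran-2-yl}but-3-en-2-yl 2-(bromomethyl)acrylate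
Conditions: DCC, DMAP (5 mol %), CH2Cl2, −20 to 0 °C
Reagents that add atoms: none
Why: Carbodiimide esterification (Steglich type) acylates the secondary allylic alcohol with retention at C8 and brings in C11, C12 and C13; low temperature and little DMAP limit attack on the allylic bromide.

Step 8
Reactants: 14 (2S)-1-{(2R)-5-{(Z)-4-[(tert-butyldimethylsilyl)oxy]but-2-en-2-yl}-2-methyl-3-oxo-2,3-dihydrofuran-2-yl}but-3-en-2-yl 2-(bromomethyl)acrylate
Product: 15 (2R)-2-{[(2S)-4-(bromomethyl)-5-oxo-2,5-dihydrofuran-2-yl]methyl}-5-{(Z)-4-[(tert-butyldimethylsilyl)oxy]but-2-en-2-yl}-2-methylfuran-3(2H)-one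
Conditions: second-generation Grubbs catalyst (5 mol %), CH2Cl2, 40 °C
Reagents that add atoms: none
Why: Ring-closing metathesis between the C7 vinyl group and the acrylate gives the five-membered butenolide (ring C) with loss of ethene, a standard route to α-substituted butenolides; the trisubstituted and conjugated alkenes elsewhere should not engage and C8 is untouched.

Step 9
Reactants: 15 (2R)-2-{[(2S)-4-(bromomethyl)-5-oxo-2,5-dihydrofuran-2-yl]methyl}-5-{(Z)-4-[(tert-butyldimethylsilyl)oxy]but-2-en-2-yl}-2-methylfuran-3(2H)-one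
Product: 16 (2R)-2-{[(2S)-4-(bromomethyl)-5-oxo-2,5-dihydrofuran-2-yl]methyl}-5-[(Z)-4-hydroxybut-2-en-2-yl]-2-methylfuran-3(2H)-one
Conditions: HF·pyridine, pyridine, THF, 0 °C
Reagents that add atoms: none
Why: Buffered fluoride cleaves the primary allylic silyl ether while the allylic bromide and the butenolide with its acidic C8–H are left alone, which basic fluoride sources would not guarantee.

Step 10
Reactants: 16 (2R)-2-{[(2S)-4-(bromomethyl)-5-oxo-2,5-dihydrofuran-2-yl]methyl}-5-[(Z)-4-hydroxybut-2-en-2-yl]-2-methylfuran-3(2H)-one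
Product: 17 (Z)-3-{(5R)-5-{[(2S)-4-(bromomethyl)-5-oxo-2,5-dihydrofuran-2-yl]methyl}-5-methyl-4-oxo-4,5-dihydrofuran-2-yl}but-2-enal
Conditions: 1,1,1-triacetoxy-1,1-dihydro-1,2-benziodoxol-3(1H)-one (DMP), CH2Cl2, 0 °C
Reagents that add atoms: none
Why: The periodinane oxidises the allylic alcohol to the C6 enal under neutral, non-isomerising conditions, so the Z geometry that brings C6 within reach of C7 is kept.

Step 11
Reactants: 17 (Z)-3-{(5R)-5-{[(2S)-4-(bromomethyl)-5-oxo-2,5-dihydrofuran-2-yl]methyl}-5-methyl-4-oxo-4,5-dihydrofuran-2-yl}but-2-enal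
Product: 18 (6R,7S,8S,10R)-3,10-epoxy-6-hydroxy-1-oxogermacra-2,4Z,11(13)-trien-12,8-olide
Conditions: CrCl2 (8 equiv), THF, 2 mM, rt; aqueous work-up
Reagents that add atoms: none
Why: Divalent chromium inserts into the allylic C–Br bond and the allylchromium species adds through C7 to the C6 aldehyde (Nozaki–Hiyama/Barbier-type allylation, known for ten-membered germacranolide ring closures and for bromomethylbutenolides), which closes ring A and turns the butenolide into the α-methylene lactone; attack on the butenolide face opposite to the C9 substituent should give the trans lactone at C7, and the chair transition state with the ring-locked E-type allyl unit the anti C6/C7 relation, i.e. the configuration of the target.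

Step 12
Reactants: 19 (R)-(2-methyloxiran-2-yl)methanol
Product: 21 (S)-2-methyloxirane-2-carboxylic acid, via epoxy aldehyde 20 (not isolated)
Conditions: RuCl3·xH2O (2 mol %), NaIO4, MeCN/EtOAc/H2O, 0 °C
Reagents that add atoms: water, O
Why: Catalytically generated RuO4 oxidises the primary alcohol through the aldehyde hydrate to the acid without opening the epoxide; the purchased stereocenter is not touched (the descriptor changes from R to S only through the priority rules).

Step 13
Reactants: 18 (6R,7S,8S,10R)-3,10-epoxy-6-hydroxy-1-oxogermacra-2,4Z,11(13)-trien-12,8-olide; 21 (S)-2-methyloxirane-2-carboxylic acid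
Product: 22 (6R,7R,8S,10R)-3,10-epoxy-1-oxogermacra-2,4Z,11(13)-trien-12,8-olid-6-yl (S)-2-methyloxirane-2-carboxylate (CNP0321429.1)
Conditions: DCC, DMAP (0.2 equiv), CH2Cl2, 0 °C to rt
Reagents that add atoms: none
Why: Steglich esterification acylates the only free hydroxyl (O6) with retention at C6; DMAP adds only reversibly to the α-methylene lactone, and the epoxide and the furanone are stable to these conditions.

**Compound list**

1 | (Z)-3-methylpent-2-en-4-yn-1-ol | C#C/C(C)=C\CO | starting material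
2 | tert-butyldimethyl{[(Z)-3-methylpent-2-en-4-yn-1-yl]oxy}silane | C#C/C(C)=C\CO[Si](C)(C)C(C)(C)C | intermediate
3 | allyl chloroformate | C=CCOC(=O)Cl | starting material
4 | allyl (Z)-6-[(tert-butyldimethylsilyl)oxy]-4-methylhex-4-en-2-ynoate | C=CCOC(=O)C#C/C(C)=C\CO[Si](C)(C)C(C)(C)C | intermediate
5 | allyl lactate (allyl 2-hydroxypropanoate, racemic) | CC(O)C(=O)OCC=C | starting material
6 | allyl (4Z)-3-{[1-(allyloxy)-1-oxopropan-2-yl]oxy}-6-[(tert-butyldimethylsilyl)oxy]-4-methylhexa-2,4-dienoate (2E/2Z mixture, racemic; oxa-Michael adduct) | C=CCOC(=O)C(C)OC(=CC(=O)OCC=C)/C(C)=C\CO[Si](C)(C)C(C)(C)C | intermediate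
7 | allyl 5-{(Z)-4-[(tert-butyldimethylsilyl)oxy]but-2-en-2-yl}-2-methyl-3-oxo-2,3-dihydrofuran-2-carboxylate (racemic) | C=CCOC(=O)C1(C)OC(=CC1=O)/C(C)=C\CO[Si](C)(C)C(C)(C)C | intermediate
8 | (R)-2-allyl-5-{(Z)-4-[(tert-butyldimethylsilyl)oxy]but-2-en-2-yl}-2-methylfuran-3(2H)-one | C=CC[C@@]1(C)OC(=CC1=O)/C(C)=C\CO[Si](C)(C)C(C)(C)C | intermediate
9 | (2R)-5-{(Z)-4-[(tert-butyldimethylsilyl)oxy]but-2-en-2-yl}-2-(2,3-dihydroxypropyl)-2-methylfuran-3(2H)-one (both carbinol epimers) | OCC(O)C[C@@]1(C)OC(=CC1=O)/C(C)=C\CO[Si](C)(C)C(C)(C)C | intermediate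
10 | 2-{(2R)-5-{(Z)-4-[(tert-butyldimethylsilyl)oxy]but-2-en-2-yl}-2-methyl-3-oxo-2,3-dihydrofuran-2-yl}acetaldehyde | O=CC[C@@]1(C)OC(=CC1=O)/C(C)=C\CO[Si](C)(C)C(C)(C)C | intermediate
11 | vinyl bromide | C=CBr | starting material
12 | (2R)-5-{(Z)-4-[(tert-butyldimethylsilyl)oxy]but-2-en-2-yl}-2-[(2S)-2-hydroxybut-3-en-1-yl]-2-methylfuran-3(2H)-one | O[C@H](C=C)C[C@@]1(C)OC(=CC1=O)/C(C)=C\CO[Si](C)(C)C(C)(C)C | intermediate
13 | 2-(bromomethyl)acrylic acid | C=C(CBr)C(=O)O | starting material
14 | (2S)-1-{(2R)-5-{(Z)-4-[(tert-butyldimethylsilyl)oxy]but-2-en-2-yl}-2-methyl-3-oxo-2,3-dihydrofuran-2-yl}but-3-en-2-yl 2-(bromomethyl)acrylate | C=C(CBr)C(=O)O[C@H](C=C)C[C@@]1(C)OC(=CC1=O)/C(C)=C\CO[Si](C)(C)C(C)(C)C | intermediate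
15 | (2R)-2-{[(2S)-4-(bromomethyl)-5-oxo-2,5-dihydrofuran-2-yl]methyl}-5-{(Z)-4-[(tert-butyldimethylsilyl)oxy]but-2-en-2-yl}-2-methylfuran-3(2H)-one | O=C1O[C@@H](C[C@@]2(C)OC(=CC2=O)/C(C)=C\CO[Si](C)(C)C(C)(C)C)C=C1CBr | intermediate
16 | (2R)-2-{[(2S)-4-(bromomethyl)-5-oxo-2,5-dihydrofuran-2-yl]methyl}-5-[(Z)-4-hydroxybut-2-en-2-yl]-2-methylfuran-3(2H)-one | O=C1O[C@@H](C[C@@]2(C)OC(=CC2=O)/C(C)=C\CO)C=C1CBr | intermediate
17 | (Z)-3-{(5R)-5-{[(2S)-4-(bromomethyl)-5-oxo-2,5-dihydrofuran-2-yl]methyl}-5-methyl-4-oxo-4,5-dihydrofuran-2-yl}but-2-enal | O=C1O[C@@H](C[C@@]2(C)OC(=CC2=O)/C(C)=C\C=O)C=C1CBr | intermediate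
18 | (6R,7S,8S,10R)-3,10-epoxy-6-hydroxy-1-oxogermacra-2,4Z,11(13)-trien-12,8-olide | C=C1C(=O)O[C@H]2C[C@@]3(C)OC(=CC3=O)/C(C)=C\[C@@H](O)[C@H]12 | intermediate
19 | (R)-(2-methyloxiran-2-yl)methanol | OC[C@]1(C)CO1 | starting material
20 | (S)-2-methyloxirane-2-carbaldehyde | O=C[C@]1(C)CO1 | intermediate
21 | (S)-2-methyloxirane-2-carboxylic acid | OC(=O)[C@]1(C)CO1 | intermediate
22 | (6R,7R,8S,10R)-3,10-epoxy-1-oxogermacra-2,4Z,11(13)-trien-12,8-olid-6-yl (S)-2-methyloxirane-2-carboxylate | C=C1C(=O)O[C@H]2C[C@@]3(C)OC(=CC3=O)/C(C)=C\[C@@H](OC(=O)[C@]3(C)CO3)[C@H]12 | target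

**Count and risks**

Total step count: 13. Longest linear sequence: 12 steps (steps 1 to 11 and 13); step 12 is a one-step side branch.

The three steps most likely to fail:

Step 11 (ring closure). The aldehyde may be attacked from the wrong face inside the medium-ring transition state, so that the C6 epimer forms, and oligomerisation may compete with closure. Fallback: the epimeric alcohol, (6S,7S,8S,10R)-3,10-epoxy-6-hydroxy-1-oxogermacra-2,4Z,11(13)-trien-12,8-olide F1, is not acylated with retention but esterified with inversion, by a Mitsunobu reaction with acid 21 (PPh3, DIAD, toluene, 0 °C), which should give 22 directly. This fallback sets out from 17 and comes back to the route at 22.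

Step 3 (key step). The oxa-Michael adduct may be trapped as the isomer with the ester trans to the ether oxygen, or allyloxide and ynoate 4 may oligomerise faster than the Dieckmann closure. Fallback: the order of bond formation is reversed with a Chan rearrangement. Alkyne 2 is lithiated and carboxylated (n-BuLi, CO2, THF, −78 °C) to (Z)-6-[(tert-butyldimethylsilyl)oxy]-4-methylhex-4-en-2-ynoic acid F2. F2 is coupled with 5 (DCC, DMAP, CH2Cl2) to the O-acyl lactate 1-(allyloxy)-1-oxopropan-2-yl (Z)-6-[(tert-butyldimethylsilyl)oxy]-4-methylhex-4-en-2-ynoate F3. LiHMDS (THF, −78 °C to rt) then forms the lactate enolate, which should take the acyl group from oxygen to carbon (1,2-acyl shift, C1–C10). The tertiary alkoxide of the resulting α-hydroxy ynone, allyl (Z)-8-[(tert-butyldimethylsilyl)oxy]-2-hydroxy-2,6-dimethyl-3-oxooct-6-en-4-ynoate F4, should add 5-endo-dig to C3 and give 7. This fallback sets out from 2 and 5 and comes back at 7.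

Step 4 (C10 stereocenter). Facial discrimination on the planar oxidofuran enolate may be low, and allylation at the ring CH carbon or at oxygen may compete. Fallback: catalyst control at C10 is given up and the reagent-controlled C8 center is used to resolve it. Achiral Tsuji allylation of 7 (Pd(PPh3)4, THF) gives racemic 2-allyl-5-{(Z)-4-[(tert-butyldimethylsilyl)oxy]but-2-en-2-yl}-2-methylfuran-3(2H)-one F5. The conditions of step 5 give the racemic diol 5-{(Z)-4-[(tert-butyldimethylsilyl)oxy]but-2-en-2-yl}-2-(2,3-dihydroxypropyl)-2-methylfuran-3(2H)-one F6 and then the racemic aldehyde 2-{5-[(Z)-4-[(tert-butyldimethylsilyl)oxy]but-2-en-2-yl]-2-methyl-3-oxo-2,3-dihydrofuran-2-yl}acetaldehyde F7. The asymmetric vinylation of step 6 should then give 12 together with its C10 epimer (2S)-5-{(Z)-4-[(tert-butyldimethylsilyl)oxy]but-2-en-2-yl}-2-[(2S)-2-hydroxybut-3-en-1-yl]-2-methylfuran-3(2H)-one F8; the two diastereomers are separated by chromatography and 12 is carried on. This fallback sets out from 7 and comes back at 12.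

**Further compounds**

F1 | step 11 | (6S,7S,8S,10R)-3,10-epoxy-6-hydroxy-1-oxogermacra-2,4Z,11(13)-trien-12,8-olide | C=C1C(=O)O[C@H]2C[C@@]3(C)OC(=CC3=O)/C(C)=C\[C@H](O)[C@H]12
F2 | step 3 | (Z)-6-[(tert-butyldimethylsilyl)oxy]-4-methylhex-4-en-2-ynoic acid | OC(=O)C#C/C(C)=C\CO[Si](C)(C)C(C)(C)C
F3 | step 3 | 1-(allyloxy)-1-oxopropan-2-yl (Z)-6-[(tert-butyldimethylsilyl)oxy]-4-methylhex-4-en-2-ynoate (racemic) | C=CCOC(=O)C(C)OC(=O)C#C/C(C)=C\CO[Si](C)(C)C(C)(C)C
F4 | step 3 | allyl (Z)-8-[(tert-butyldimethylsilyl)oxy]-2-hydroxy-2,6-dimethyl-3-oxooct-6-en-4-ynoate (racemic) | C=CCOC(=O)C(C)(O)C(=O)C#C/C(C)=C\CO[Si](C)(C)C(C)(C)C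
F5 | step 4 | 2-allyl-5-{(Z)-4-[(tert-butyldimethylsilyl)oxy]but-2-en-2-yl}-2-methylfuran-3(2H)-one (racemic) | C=CCC1(C)OC(=CC1=O)/C(C)=C\CO[Si](C)(C)C(C)(C)C
F6 | step 4 | 5-{(Z)-4-[(tert-butyldimethylsilyl)oxy]but-2-en-2-yl}-2-(2,3-dihydroxypropyl)-2-methylfuran-3(2H)-one (racemic, both carbinol epimers) | OCC(O)CC1(C)OC(=CC1=O)/C(C)=C\CO[Si](C)(C)C(C)(C)C
F7 | step 4 | 2-{5-[(Z)-4-[(tert-butyldimethylsilyl)oxy]but-2-en-2-yl]-2-methyl-3-oxo-2,3-dihydrofuran-2-yl}acetaldehyde (racemic) | O=CCC1(C)OC(=CC1=O)/C(C)=C\CO[Si](C)(C)C(C)(C)C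
F8 | step 4 | (2S)-5-{(Z)-4-[(tert-butyldimethylsilyl)oxy]but-2-en-2-yl}-2-[(2S)-2-hydroxybut-3-en-1-yl]-2-methylfuran-3(2H)-one | O[C@H](C=C)C[C@]1(C)OC(=CC1=O)/C(C)=C\CO[Si](C)(C)C(C)(C)C
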